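**Retrosynthetic overview**

1. Target 21 comes from its hexabenzyl ether 20 by hydrogenolysis in the last step.
2. Ring C of the flavanone (O1, C2, C3, C4, C4a, C8a) is closed last by an aryne annulation. An alkoxide oxygen adds to C8a and the aryl anion at C4a captures the ester carbon C4 (ring-closing C4–C4a bond). The partners are ortho-silylaryl triflate 13 and the (S)-β-hydroxy ester 16, which brings C2 with its configuration.
3. Enabling feature: O1 and the C4 carbonyl sit on the neighbouring carbons C8a and C4a of ring A and are 1,3-related through C2–C3, so ring C maps onto an aryne C4a≡C8a plus a β-oxy ester. The oxygen on C5 beside C4a, with only hydrogen on C8 beside C8a, steers the oxygen nucleophile to C8a. The phloroglucinol pattern of ring A supplies the C8a oxygen as the triflate.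
4. 13 comes from a Negishi coupling (biaryl bond C6–C8'') of 8-iodo-tri-O-benzylapigenin 3 with the arylzinc made from the silylated phloroglucinol unit 8, then O-desilylation and triflation. 8 comes from 3,5-bis(benzyloxy)phenol by ortho-bromination and a retro-Brook shift.
5. Ring order: the flavone rings are bought as apigenin, ring A of the flavanone is bought as a phloroglucinol ether, ring C is formed in the key step. C2 is set by asymmetric transfer hydrogenation of β-keto ester 15.

Key step: step 10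

Remark: the target is written without a configuration for the C6–C8'' biaryl axis, which carries four ortho oxygen substituents. The route sets only C2 (S) and leaves the axis uncontrolled, so 11–13 are racemic about it and 20 and 21 may form as a pair of rotamers about it. Flavanone atoms are numbered O1, C2, C3, C4, C4a, C5–C8, C8a; flavone atoms carry double primes.

**Route**

Step 1
Reactants: 1 apigenin
Product: 2 5,7-bis(benzyloxy)-2-[4-(benzyloxy)phenyl]-4H-chromen-4-one
Conditions: BnBr (excess), K2CO3, DMF, 80 °C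
Reagents that add atoms: benzyl bromide, BrCc1ccccc1
Why: Williamson etherification of all three phenols, with excess reagent and heat to alkylate the chelated 5-hydroxyl as well.

Step 2
Reactants: 2 5,7-bis(benzyloxy)-2-[4-(benzyloxy)phenyl]-4H-chromen-4-one
Product: 3 5,7-bis(benzyloxy)-2-[4-(benzyloxy)phenyl]-8-iodo-4H-chromen-4-one
Conditions: I2, CF3CO2Ag, CH2Cl2, rt, dark
Reagents that add atoms: iodine, II
Why: electrophilic aromatic iodination, expected at C8'' because it is ortho and para to the two ether oxygens and ortho to the ring oxygen, while C6'' lies between two alkoxy groups and the 4-benzyloxyphenyl ring is deactivated by the pyranone.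

Step 3
Reactants: 4 3,5-bis(benzyloxy)phenol
Product: 5 3,5-bis(benzyloxy)-2-bromophenol
Conditions: NBS (1 equiv), CH2Cl2, −78 °C
Reagents that add atoms: N-bromosuccinimide, O=C1CCC(=O)N1Br
Why: electrophilic bromination of a phenol at low temperature, expected ortho to the free hydroxyl because the position between the two benzyloxy groups is the most crowded, with one equivalent to stop at the monobromide.

Step 4
Reactants: 5 3,5-bis(benzyloxy)-2-bromophenol
Product: 8 [3,5-bis(benzyloxy)-2-(trimethylsilyl)phenoxy]tri(propan-2-yl)silane, via aryl trimethylsilyl ether 6 (not isolated), via lithium phenoxide 7 (not isolated)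
Conditions: HMDS, THF, 65 °C, evaporate; n-BuLi, THF, −100 → −78 °C; TIPSOTf, −78 °C → rt
Reagents that add atoms: hexamethyldisilazane, C[Si](C)(C)N[Si](C)(C)C; triisopropylsilyl trifluoromethanesulfonate, CC(C)[Si](C(C)C)(C(C)C)OS(=O)(=O)C(F)(F)F
Why: bromine–lithium exchange on the O-silyl ether is followed by 1,3 O→C silyl migration (retro-Brook rearrangement), the standard entry to ortho-silylphenols, and the phenoxide is then capped as the bulky TIPS ether.

Step 5
Reactants: 8 [3,5-bis(benzyloxy)-2-(trimethylsilyl)phenoxy]tri(propan-2-yl)silane and 3 5,7-bis(benzyloxy)-2-[4-(benzyloxy)phenyl]-8-iodo-4H-chromen-4-one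
Product: 11 5,7-bis(benzyloxy)-2-[4-(benzyloxy)phenyl]-8-{2,6-bis(benzyloxy)-3-(trimethylsilyl)-4-[tri(propan-2-yl)silyloxy]phenyl}-4H-chromen-4-one, via aryllithium 9 (not isolated), via arylzinc chloride 10 (not isolated)
Conditions: n-BuLi, THF, 0 °C; ZnCl2, THF, 0 °C → rt; then 3, Pd2(dba)3, SPhos, THF/NMP, 65 °C
Reagents that add atoms: none
Why: directed ortho-lithiation at the only ring C–H flanked by two ether oxygens (the other is shielded by the non-coordinating OTIPS group), transmetalation to zinc so that the flavone ketone is tolerated, and Negishi cross-coupling at zerovalent palladium with a dialkylbiarylphosphine, a combination suited to tetra-ortho-substituted biaryls.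

Step 6
Reactants: 11 5,7-bis(benzyloxy)-2-[4-(benzyloxy)phenyl]-8-{2,6-bis(benzyloxy)-3-(trimethylsilyl)-4-[tri(propan-2-yl)silyloxy]phenyl}-4H-chromen-4-one
Product: 12 5,7-bis(benzyloxy)-2-[4-(benzyloxy)phenyl]-8-[2,6-bis(benzyloxy)-4-hydroxy-3-(trimethylsilyl)phenyl]-4H-chromen-4-one
Conditions: TBAF, AcOH, THF, 0 °C
Reagents that add atoms: none
Why: fluoride cleaves the aryl Si–O bond, and buffering with acetic acid should leave the C–Si bond of the electron-rich ring untouched.

Step 7
Reactants: 12 5,7-bis(benzyloxy)-2-[4-(benzyloxy)phenyl]-8-[2,6-bis(benzyloxy)-4-hydroxy-3-(trimethylsilyl)phenyl]-4H-chromen-4-one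
Product: 13 3,5-bis(benzyloxy)-4-{5,7-bis(benzyloxy)-2-[4-(benzyloxy)phenyl]-4-oxo-4H-chromen-8-yl}-2-(trimethylsilyl)phenyl trifluoromethanesulfonate
Conditions: PhNTf2, DBU, MeCN, rt
Reagents that add atoms: N-phenylbis(trifluoromethanesulfonimide), O=S(=O)(N(c1ccccc1)S(=O)(=O)C(F)(F)F)C(F)(F)F
Why: O-triflation of the phenoxide with a mild triflyl donor, the usual last step to an ortho-silylaryl triflate, compatible with the flavone and the C-silyl group.

Step 8
Reactants: 14 1-[4-(benzyloxy)phenyl]ethan-1-one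
Product: 15 methyl 3-[4-(benzyloxy)phenyl]-3-oxopropanoate
Conditions: NaH, (MeO)2CO, THF, reflux; then aq. HCl
Reagents that add atoms: dimethyl carbonate, COC(=O)OC
Why: crossed Claisen condensation of the ketone enolate with dimethyl carbonate, driven by deprotonation of the β-keto ester formed.

Step 9
Reactants: 15 methyl 3-[4-(benzyloxy)phenyl]-3-oxopropanoate
Product: 16 methyl (3S)-3-[4-(benzyloxy)phenyl]-3-hydroxypropanoate
Conditions: RuCl(p-cymene)[(S,S)-TsDPEN] (1 mol %), HCO2H/Et3N (5:2), DMF, 40 °C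
Reagents that add atoms: none
Why: Noyori asymmetric transfer hydrogenation of the aryl ketone, in which the (S,S)-ligand is expected to give the (S)-carbinol in the same sense as for acetophenone through the CH–π contact between the substrate aryl group and the cymene ligand in the six-membered transition state.

Step 10
Reactants: 13 3,5-bis(benzyloxy)-4-{5,7-bis(benzyloxy)-2-[4-(benzyloxy)phenyl]-4-oxo-4H-chromen-8-yl}-2-(trimethylsilyl)phenyl trifluoromethanesulfonate and 16 methyl (3S)-3-[4-(benzyloxy)phenyl]-3-hydroxypropanoate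
Product: 20 (2S)-5,7-bis(benzyloxy)-2-[4-(benzyloxy)phenyl]-6-{5,7-bis(benzyloxy)-2-[4-(benzyloxy)phenyl]-4-oxo-4H-chromen-8-yl}-2,3-dihydro-4H-chromen-4-one, via silyl ether 17 (not isolated), via aryne 18 (not isolated), via aryl caesium adduct 19 (not isolated)
Conditions: 16 (1.5 equiv), HMDS, TMSCl (cat.), THF, 50 °C, evaporate; then 13, CsF (4 equiv), DME, 0 °C → rt; AcOH quench
Reagents that add atoms: none
Why: Proposed new method: fluoride removes the C-silyl group of 13 with loss of triflate to give aryne 18 and at the same time frees the caesium alkoxide of 17 in a medium without O–H bonds, the alkoxide adds to aryne carbon C8a, and the aryl anion 19 so formed at C4a attacks the methyl ester and expels methoxide, so that the O1–C8a bond and the ring-closing C4–C4a bond are made in one operation. The closest known reaction type is the CsF-mediated annulation of arynes with methyl salicylates to xanthones (phenoxide addition, then intramolecular acyl capture by the aryl anion), which has not been shown for an aliphatic β-hydroxy ester. Ring C is closed by a 6-exo-trig addition of the C4a anion to the ester carbonyl followed by loss of methoxide, a net [4+2] annulation of the two aryne carbons with the O–C2–C3–C4 unit. No stereocentre is formed: C2 is carried over from 16 because neither its C–O nor its C–H bond is touched, and the aprotic, cold conditions are chosen to hold back retro-aldol cleavage of the alkoxide and base-induced opening of the product. The step needs oxygen at C8a and the acyl carbon at C4a, and this is secured by the benzyloxy group on C5 beside the triple bond, whose inductive pull distorts the aryne so that the far carbon C8a is the electrophilic one and the anion develops at C4a next to oxygen, while C8 carries only hydrogen and gives no steric bias the other way (the same sense as known additions to 3-alkoxy- and 3,5-dialkoxyarynes). The absence of a proton source should let the six-membered acyl capture outrun quenching of the aryl anion, and the flavone carbonyl, an untethered vinylogous ester, should not compete.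

Step 11
Reactants: 20 (2S)-5,7-bis(benzyloxy)-2-[4-(benzyloxy)phenyl]-6-{5,7-bis(benzyloxy)-2-[4-(benzyloxy)phenyl]-4-oxo-4H-chromen-8-yl}-2,3-dihydro-4H-chromen-4-one
Product: 21 (2S)-6-[5,7-dihydroxy-2-(4-hydroxyphenyl)-4-oxo-4H-chromen-8-yl]-5,7-dihydroxy-2-(4-hydroxyphenyl)-2,3-dihydro-4H-chromen-4-one
Conditions: H2 (1 atm), Pd/C, THF/MeOH, rt
Reagents that add atoms: none
Why: hydrogenolysis of the six aryl benzyl ethers under neutral conditions, which should leave C2 untouched because neither acid nor base is present, and should be faster than reduction of the flavone double bond or the ketones at one atmosphere.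

**Compound list**

1 | apigenin | O=c1cc(-c2ccc(O)cc2)oc2cc(O)cc(O)c12 | starting material
2 | 5,7-bis(benzyloxy)-2-[4-(benzyloxy)phenyl]-4H-chromen-4-one | O=c1cc(-c2ccc(OCc3ccccc3)cc2)oc2cc(OCc3ccccc3)cc(OCc3ccccc3)c12 | intermediate
3 | 5,7-bis(benzyloxy)-2-[4-(benzyloxy)phenyl]-8-iodo-4H-chromen-4-one | O=c1cc(-c2ccc(OCc3ccccc3)cc2)oc2c(I)c(OCc3ccccc3)cc(OCc3ccccc3)c12 | intermediate
4 | 3,5-bis(benzyloxy)phenol | Oc1cc(OCc2ccccc2)cc(OCc2ccccc2)c1 | starting material
5 | 3,5-bis(benzyloxy)-2-bromophenol | Oc1cc(OCc2ccccc2)cc(OCc2ccccc2)c1Br | intermediate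
6 | [3,5-bis(benzyloxy)-2-bromophenoxy]trimethylsilane | C[Si](C)(C)Oc1cc(OCc2ccccc2)cc(OCc2ccccc2)c1Br | intermediate
7 | lithium 3,5-bis(benzyloxy)-2-(trimethylsilyl)phenoxide | [Li+].[O-]c1cc(OCc2ccccc2)cc(OCc2ccccc2)c1[Si](C)(C)C | intermediate
8 | [3,5-bis(benzyloxy)-2-(trimethylsilyl)phenoxy]tri(propan-2-yl)silane | CC(C)[Si](C(C)C)(C(C)C)Oc1cc(OCc2ccccc2)cc(OCc2ccccc2)c1[Si](C)(C)C | intermediate
9 | {2,6-bis(benzyloxy)-3-(trimethylsilyl)-4-[tri(propan-2-yl)silyloxy]phenyl}lithium | CC(C)[Si](C(C)C)(C(C)C)Oc1cc(OCc2ccccc2)c([Li])c(OCc2ccccc2)c1[Si](C)(C)C | intermediate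
10 | chloro{2,6-bis(benzyloxy)-3-(trimethylsilyl)-4-[tri(propan-2-yl)silyloxy]phenyl}zinc | CC(C)[Si](C(C)C)(C(C)C)Oc1cc(OCc2ccccc2)c([Zn]Cl)c(OCc2ccccc2)c1[Si](C)(C)C | intermediate
11 | 5,7-bis(benzyloxy)-2-[4-(benzyloxy)phenyl]-8-{2,6-bis(benzyloxy)-3-(trimethylsilyl)-4-[tri(propan-2-yl)silyloxy]phenyl}-4H-chromen-4-one | O=c1cc(-c2ccc(OCc3ccccc3)cc2)oc2c(-c3c(OCc4ccccc4)cc(O[Si](C(C)C)(C(C)C)C(C)C)c([Si](C)(C)C)c3OCc3ccccc3)c(OCc3ccccc3)cc(OCc3ccccc3)c12 | intermediate
12 | 5,7-bis(benzyloxy)-2-[4-(benzyloxy)phenyl]-8-[2,6-bis(benzyloxy)-4-hydroxy-3-(trimethylsilyl)phenyl]-4H-chromen-4-one | O=c1cc(-c2ccc(OCc3ccccc3)cc2)oc2c(-c3c(OCc4ccccc4)cc(O)c([Si](C)(C)C)c3OCc3ccccc3)c(OCc3ccccc3)cc(OCc3ccccc3)c12 | intermediate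
13 | 3,5-bis(benzyloxy)-4-{5,7-bis(benzyloxy)-2-[4-(benzyloxy)phenyl]-4-oxo-4H-chromen-8-yl}-2-(trimethylsilyl)phenyl trifluoromethanesulfonate | O=c1cc(-c2ccc(OCc3ccccc3)cc2)oc2c(-c3c(OCc4ccccc4)cc(OS(=O)(=O)C(F)(F)F)c([Si](C)(C)C)c3OCc3ccccc3)c(OCc3ccccc3)cc(OCc3ccccc3)c12 | intermediate
14 | 1-[4-(benzyloxy)phenyl]ethan-1-one | CC(=O)c1ccc(OCc2ccccc2)cc1 | starting material
15 | methyl 3-[4-(benzyloxy)phenyl]-3-oxopropanoate | COC(=O)CC(=O)c1ccc(OCc2ccccc2)cc1 | intermediate
16 | methyl (3S)-3-[4-(benzyloxy)phenyl]-3-hydroxypropanoate | COC(=O)C[C@@H](c1ccc(OCc2ccccc2)cc1)O | intermediate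
17 | methyl (3S)-3-[4-(benzyloxy)phenyl]-3-[(trimethylsilyl)oxy]propanoate | COC(=O)C[C@@H](c1ccc(OCc2ccccc2)cc1)O[Si](C)(C)C | intermediate
18 | 5,7-bis(benzyloxy)-2-[4-(benzyloxy)phenyl]-8-[2,6-bis(benzyloxy)-3,4-didehydrophenyl]-4H-chromen-4-one (aryne) | C1#CC=C(OCc2ccccc2)C(c2c(OCc3ccccc3)cc(OCc3ccccc3)c3c(=O)cc(-c4ccc(OCc5ccccc5)cc4)oc23)=C1OCc1ccccc1 | intermediate
19 | caesium aryl anion from addition of the alkoxide of 17 to 18 (carbanion at C4a, ether oxygen at C8a) | [Cs+].COC(=O)C[C@@H](c1ccc(OCc2ccccc2)cc1)Oc1cc(OCc2ccccc2)c(-c2c(OCc3ccccc3)cc(OCc3ccccc3)c3c(=O)cc(-c4ccc(OCc5ccccc5)cc4)oc23)c(OCc2ccccc2)[c-]1 | intermediate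
20 | (2S)-5,7-bis(benzyloxy)-2-[4-(benzyloxy)phenyl]-6-{5,7-bis(benzyloxy)-2-[4-(benzyloxy)phenyl]-4-oxo-4H-chromen-8-yl}-2,3-dihydro-4H-chromen-4-one | O=C1C[C@@H](c2ccc(OCc3ccccc3)cc2)Oc2cc(OCc3ccccc3)c(-c3c(OCc4ccccc4)cc(OCc4ccccc4)c4c(=O)cc(-c5ccc(OCc6ccccc6)cc5)oc34)c(OCc3ccccc3)c21 | intermediate
21 | (2S)-6-[5,7-dihydroxy-2-(4-hydroxyphenyl)-4-oxo-4H-chromen-8-yl]-5,7-dihydroxy-2-(4-hydroxyphenyl)-2,3-dihydro-4H-chromen-4-one | O=C1C[C@@H](c2ccc(O)cc2)Oc2cc(O)c(-c3c(O)cc(O)c4c(=O)cc(-c5ccc(O)cc5)oc34)c(O)c21 | target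

**Step count and risks**

Total step count: 11. Longest linear sequence: 7 steps (steps 3, 4, 5, 6, 7, 10, 11, from 3,5-bis(benzyloxy)phenol).

Steps most likely to fail:

1. Step 10. The aryl anion may be quenched before it captures the ester, the caesium alkoxide may fragment by retro-aldol cleavage, or the product may open at C2–O1 under the basic conditions with loss of configuration. The fallback uses known chemistry, sets out from 12 and comes back at 20. Protodesilylation of 12 with CF3CO2H in CH2Cl2 should give the symmetrical phenol 5,7-bis(benzyloxy)-2-[4-(benzyloxy)phenyl]-8-[2,6-bis(benzyloxy)-4-hydroxyphenyl]-4H-chromen-4-one F1. Reduction of 15 with the (R,R)-catalyst should give methyl (3R)-3-[4-(benzyloxy)phenyl]-3-hydroxypropanoate F2. A Mitsunobu reaction of F1 with F2 (PPh3, DIAD, toluene, 0 °C) should give, with inversion, the (S)-aryl ether ester F3. Neutral hydrolysis with Me3SnOH should give the acid F4. Trifluoroacetic anhydride in CH2Cl2 at 0 °C should convert F4 into the mixed anhydride F5, which closes the same C4–C4a bond by intramolecular Friedel–Crafts acylation to give 20; the two positions ortho to the ether oxygen are equivalent, so only one constitution can form.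

2. Step 5. Benzylic deprotonation followed by Wittig rearrangement may compete with ring metalation, and metalation at the position crowded by the benzyloxy group that the silyl group pushes towards it may be slow. The fallback replaces deprotonation by halogen–lithium exchange, sets out from 4 and comes back at 9. Silylation of 4 (TIPSCl, imidazole) should give [3,5-bis(benzyloxy)phenoxy]tri(propan-2-yl)silane F6. Lithiation of this symmetrical ether between the two benzyloxy groups (n-BuLi, THF, 0 °C) should give the aryllithium F7, and a quench with BrCF2CF2Br the bromide F8. Iodination with NIS at the only free ring position type should give the bromo iodide F9. Selective iodine–lithium exchange (one equivalent of n-BuLi, −100 °C) should give the aryllithium F10, and a TMSCl quench the C-silyl bromide F11. Bromine–lithium exchange of F11 (n-BuLi, −78 °C) then gives 9, which continues through zincation and coupling as in step 5.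

3. Step 11. The flavone C2''–C3'' double bond may be over-reduced, the benzylic C2–O1 bond may be hydrogenolysed, or the hindered benzyl ethers may be cleaved incompletely. The fallback is a non-reductive debenzylation: 20 is treated with BCl3 and pentamethylbenzene as cation scavenger in CH2Cl2 at −78 °C and should give 21 directly, without a new isolated compound.

**Further compounds**

F1 | step 10 | 5,7-bis(benzyloxy)-2-[4-(benzyloxy)phenyl]-8-[2,6-bis(benzyloxy)-4-hydroxyphenyl]-4H-chromen-4-one | O=c1cc(-c2ccc(OCc3ccccc3)cc2)oc2c(-c3c(OCc4ccccc4)cc(O)cc3OCc3ccccc3)c(OCc3ccccc3)cc(OCc3ccccc3)c12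
F2 | step 10 | methyl (3R)-3-[4-(benzyloxy)phenyl]-3-hydroxypropanoate | COC(=O)C[C@H](c1ccc(OCc2ccccc2)cc1)O
F3 | step 10 | methyl (3S)-3-[4-(benzyloxy)phenyl]-3-(3,5-bis(benzyloxy)-4-{5,7-bis(benzyloxy)-2-[4-(benzyloxy)phenyl]-4-oxo-4H-chromen-8-yl}phenoxy)propanoate | COC(=O)C[C@@H](c1ccc(OCc2ccccc2)cc1)Oc1cc(OCc2ccccc2)c(-c2c(OCc3ccccc3)cc(OCc3ccccc3)c3c(=O)cc(-c4ccc(OCc5ccccc5)cc4)oc23)c(OCc2ccccc2)c1
F4 | step 10 | (3S)-3-[4-(benzyloxy)phenyl]-3-(3,5-bis(benzyloxy)-4-{5,7-bis(benzyloxy)-2-[4-(benzyloxy)phenyl]-4-oxo-4H-chromen-8-yl}phenoxy)propanoic acid | OC(=O)C[C@@H](c1ccc(OCc2ccccc2)cc1)Oc1cc(OCc2ccccc2)c(-c2c(OCc3ccccc3)cc(OCc3ccccc3)c3c(=O)cc(-c4ccc(OCc5ccccc5)cc4)oc23)c(OCc2ccccc2)c1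
F5 | step 10 | mixed anhydride of F4 with trifluoroacetic acid | O=C(C[C@@H](c1ccc(OCc2ccccc2)cc1)Oc1cc(OCc2ccccc2)c(-c2c(OCc3ccccc3)cc(OCc3ccccc3)c3c(=O)cc(-c4ccc(OCc5ccccc5)cc4)oc23)c(OCc2ccccc2)c1)OC(=O)C(F)(F)F
F6 | step 5 | [3,5-bis(benzyloxy)phenoxy]tri(propan-2-yl)silane | CC(C)[Si](C(C)C)(C(C)C)Oc1cc(OCc2ccccc2)cc(OCc2ccccc2)c1
F7 | step 5 | {2,6-bis(benzyloxy)-4-[tri(propan-2-yl)silyloxy]phenyl}lithium | CC(C)[Si](C(C)C)(C(C)C)Oc1cc(OCc2ccccc2)c([Li])c(OCc2ccccc2)c1
F8 | step 5 | [3,5-bis(benzyloxy)-4-bromophenoxy]tri(propan-2-yl)silane | CC(C)[Si](C(C)C)(C(C)C)Oc1cc(OCc2ccccc2)c(Br)c(OCc2ccccc2)c1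
F9 | step 5 | [3,5-bis(benzyloxy)-4-bromo-2-iodophenoxy]tri(propan-2-yl)silane | CC(C)[Si](C(C)C)(C(C)C)Oc1cc(OCc2ccccc2)c(Br)c(OCc2ccccc2)c1I
F10 | step 5 | {2,4-bis(benzyloxy)-3-bromo-6-[tri(propan-2-yl)silyloxy]phenyl}lithium | CC(C)[Si](C(C)C)(C(C)C)Oc1cc(OCc2ccccc2)c(Br)c(OCc2ccccc2)c1[Li]
F11 | step 5 | [3,5-bis(benzyloxy)-4-bromo-2-(trimethylsilyl)phenoxy]tri(propan-2-yl)silane | CC(C)[Si](C(C)C)(C(C)C)Oc1cc(OCc2ccccc2)c(Br)c(OCc2ccccc2)c1[Si](C)(C)C
F0 | step 11 | none | none
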